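**Plan**

1. Atom labels used below: ring O1, C2 (guaiacyl-bearing), C3 (bears the C9H2OH group), C4 (bears the C7' ketone), C5 (ring CH2).
2. Retrosynthetic cuts, in order: the two ArO–Si bonds; C3–C4 (ring closure); the enol O–Si bond at C7'; O1–C5 (oxa-Michael); the C3–C9 oxirane (back to an allylic alcohol).
3. Forward: a guaiacyl epoxy alcohol (C2, C3, C9) and a syringyl vinyl ketone (C5, C4, C7') are joined at O1–C5, the ketone is turned into its enol silane, and the tetrahydrofuran, the only ring built, closes last at C3–C4.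
4. Enabling feature: C3 carries the hydroxymethyl carbon C9, so a C3–C9 oxirane is a latent C3 radical; C4 is the α-carbon of the aryl ketone, so the C4=C7' enol silane is an exocyclic 5-exo acceptor on the C3–C2–O1–C5–C4 tether and its radical adduct is a masked ketone.
5. Stereochemistry: C2 comes from one catalytic Sharpless kinetic resolution; the oxirane carbon and the enol geometry are erased in the radical; C3 is set trans to the C2 aryl group in the cyclization; C4 is set last by equilibration α to the ketone.

Key step: step 8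

Assumption: the all-trans hydroxy ketone is taken to be more stable than its C4 epimer and that epimer's cis-fused cyclic hemiketal, as is usual for 3-acyl-4-alkyl tetrahydrofurans.

Abbreviations: TBS = tert-butyldimethylsilyl; TMS = trimethylsilyl; ArG = 4-(TBS-oxy)-3-methoxyphenyl; ArS = 4-(TBS-oxy)-3,5-dimethoxyphenyl.

**Step 1**
Reactants: 1 vanillin
Product: 2 4-(TBS-oxy)-3-methoxybenzaldehyde
Conditions: TBSCl, imidazole, DMF, rt
Reagents that add atoms: tert-butyldimethylsilyl chloride, CC(C)(C)[Si](C)(C)Cl
Why: Imidazole-promoted silylation of the phenol (silyl ether formation) masks the acidic OH for the Grignard, amide-base and trivalent-titanium steps, and no stereocenter is formed.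

**Step 2**
Reactants: 2 4-(TBS-oxy)-3-methoxybenzaldehyde
Product: 3 racemic 1-(ArG)prop-2-en-1-ol
Conditions: CH2=CHMgBr, THF, −78 to 0 °C; aq. NH4Cl
Reagents that add atoms: vinylmagnesium bromide, C=C[Mg]Br
Why: Grignard 1,2-addition to the aldehyde gives the racemic secondary allylic alcohol whose carbinol carbon becomes C2 and whose vinyl group becomes C3 and C9.

**Step 3**
Reactants: 3 racemic 1-(ArG)prop-2-en-1-ol
Product: 4 (R)-(ArG)[(S)-oxiran-2-yl]methanol (erythro)
Conditions: Ti(OiPr)4 (10 mol%), D-(−)-diisopropyl tartrate (12 mol%), t-BuOOH (0.45 equiv, anhydrous), 4 Å molecular sieves, CH2Cl2, −20 °C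
Reagents that add atoms: tert-butyl hydroperoxide, CC(C)(C)OO
Why: Sharpless kinetic resolution: with the D-(−)-tartrate ligand the (S)-allylic alcohol should be epoxidized much faster than its antipode (which is left behind and removed) and erythro-selectively, so the catalyst sets C2 (labelled R in 4 only because the oxiranyl group outranks the aryl group), while the oxirane carbon's configuration is erased later in step 8.

**Step 4**
Reactants: 5 acetosyringone
Product: 6 1-(ArS)ethan-1-one
Conditions: TBSCl, imidazole, DMF, 40 °C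
Reagents that add atoms: tert-butyldimethylsilyl chloride, CC(C)(C)[Si](C)(C)Cl
Why: Imidazole-promoted silylation of the hindered phenol (silyl ether formation) removes the acidic OH before the enone is made and used.

**Step 5**
Reactants: 6 1-(ArS)ethan-1-one
Product: 8 1-(ArS)prop-2-en-1-one, via Mannich base 7 (not isolated)
Conditions: (CH2O)n, diisopropylammonium trifluoroacetate (1 equiv), CF3CO2H (10 mol%), THF, reflux
Reagents that add atoms: formaldehyde (from paraformaldehyde), C=O; diisopropylamine (from its trifluoroacetate; its atoms stay only in 7), CC(C)NC(C)C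
Why: Mannich reaction of the methyl ketone with formaldehyde and the secondary ammonium salt followed by β-elimination of the amine in the same pot (direct α-methylenation) gives the aryl vinyl ketone, with no stereocenter formed.

**Step 6**
Reactants: 4 (R)-(ArG)[(S)-oxiran-2-yl]methanol; 8 1-(ArS)prop-2-en-1-one
Product: 9 3-{(R)-(ArG)[(S)-oxiran-2-yl]methoxy}-1-(ArS)propan-1-one
Conditions: PMe3 (10 mol%), 8 (1.3 equiv), THF, 0 °C to rt
Reagents that add atoms: none
Why: Phosphine-catalysed oxa-Michael addition, in which the PMe3–enone zwitterion deprotonates the alcohol and the ion-paired alkoxide adds to the β-carbon of 8, forms O1–C5 under near-neutral conditions that should leave the C2 stereocenter and the oxirane untouched.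

**Step 7**
Reactants: 9 3-{(R)-(ArG)[(S)-oxiran-2-yl]methoxy}-1-(ArS)propan-1-one
Product: 10 (Z)-1-(ArS)-3-{(R)-(ArG)[(S)-oxiran-2-yl]methoxy}-1-(TMS-oxy)prop-1-ene
Conditions: LDA (1.15 equiv) added to 9 and Me3SiCl (3 equiv), THF, −78 °C; Et3N, cold aq. NaHCO3/pentane; used crude
Reagents that add atoms: chlorotrimethylsilane, C[Si](C)(C)Cl
Why: Kinetic enolization with in-situ silyl trapping (silyl enol ether formation) captures the lithium enolate as the (Z)-enol silane before it can expel the β-alkoxide (E1cB), and the oxirane is inert to LDA at −78 °C.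

**Step 8**
Reactants: 10 (Z)-1-(ArS)-3-{(R)-(ArG)[(S)-oxiran-2-yl]methoxy}-1-(TMS-oxy)prop-1-ene
Product: 12 (2S,3R,4R)-2-(ArG)-4-(ArS-carbonyl)-3-(hydroxymethyl)tetrahydrofuran (3,4-cis; drawn as the expected major C4 epimer; in equilibrium with its cyclic hemiketal), via C9 trimethylsilyl ether 11 (not isolated)
Conditions: Cp2TiCl2 (2.5 equiv), Mn dust, THF, rt, slow addition of 10; then I2 (to persistent colour), 0 °C to rt; aq. Na2S2O3, then 0.5 M HCl/THF, 0 °C
Reagents that add atoms: none
Why: Proposed new method: Cp2TiCl (trivalent titanium, from Cp2TiCl2 and Mn) should open the C3–C9 oxirane by inner-sphere electron transfer to the secondary C3 radical with C9–O on tetravalent titanium, this radical adds to C4 of the aryl enol silane, and I2 then oxidizes the resulting α-silyloxy benzylic C7' radical (or its titanium adduct) to a silyloxycarbenium ion that hands Me3Si to the C9 titanium alkoxide to give 11 (capture at carbon would give a bicyclic silyl ketal that hydrolyses to the same 12). The closest known reaction type is the Nugent–RajanBabu reductive cyclization of epoxy allyl ethers to 2-aryl-3-(hydroxymethyl)tetrahydrofurans with iodine termination at the benzylic carbon, together with radical addition to silyl enol ethers followed by oxidation of the α-silyloxy radical to the ketone; their combination is what is untested. The tetrahydrofuran (O1, C2, C3, C4, C5) closes by 5-exo-trig attack on the exocyclic C4=C7' bond. C3 is controlled by the substrate: the oxirane carbon is planar in the radical, so its configuration and the enol silane geometry do not matter, and the new bond should form on the face that puts C9 trans to the pseudo-equatorial C2 aryl group in the chair-like transition state; C4 is formed here without firm control (cis to C9 expected) and is settled in step 9. The step needs opening of the oxirane toward C3 and not C9 (secured by the terminal oxirane, which gives the secondary radical), ring closure faster than capture of the C3 radical by a second Cp2TiCl (secured by slow addition of 10 and the aryl-conjugated acceptor), and oxidation at C7' only (secured by the α-silyloxy benzylic site being far easier to oxidize than any other position).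

**Step 9**
Reactants: 12 (2S,3R,4R)-2-(ArG)-4-(ArS-carbonyl)-3-(hydroxymethyl)tetrahydrofuran
Product: 14 (2S,3R,4S)-4-(4-hydroxy-3,5-dimethoxybenzoyl)-2-(4-hydroxy-3-methoxyphenyl)-3-(hydroxymethyl)tetrahydrofuran (target), via all-trans bis-silyl ketone 13 (not isolated)
Conditions: DBU (0.3 equiv), toluene, rt to 40 °C; then Bu4NF (2.5 equiv), AcOH (2.5 equiv), THF, 0 °C
Reagents that add atoms: none
Why: Base-mediated epimerization α to the ketone (thermodynamic control through the enolate) should move the aroyl group trans to the hydroxymethyl group and so set C4 in 13, after which acetic-acid-buffered fluoride cleaves both aryl silyl ethers (fluoride desilylation) without disturbing C2, C3 or C4.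

**Compound list**

1 | vanillin (4-hydroxy-3-methoxybenzaldehyde) | COc1cc(C=O)ccc1O | starting material
2 | 4-(tert-butyldimethylsilyloxy)-3-methoxybenzaldehyde | COc1cc(C=O)ccc1O[Si](C)(C)C(C)(C)C | intermediate
3 | racemic 1-[4-(tert-butyldimethylsilyloxy)-3-methoxyphenyl]prop-2-en-1-ol | COc1cc(C(O)C=C)ccc1O[Si](C)(C)C(C)(C)C | intermediate
4 | (R)-[4-(tert-butyldimethylsilyloxy)-3-methoxyphenyl][(S)-oxiran-2-yl]methanol (erythro) | COc1cc([C@@H](O)[C@@H]2CO2)ccc1O[Si](C)(C)C(C)(C)C | intermediate
5 | acetosyringone (1-(4-hydroxy-3,5-dimethoxyphenyl)ethan-1-one) | CC(=O)c1cc(OC)c(O)c(OC)c1 | starting material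
6 | 1-[4-(tert-butyldimethylsilyloxy)-3,5-dimethoxyphenyl]ethan-1-one | CC(=O)c1cc(OC)c(O[Si](C)(C)C(C)(C)C)c(OC)c1 | intermediate
7 | 3-(diisopropylamino)-1-[4-(tert-butyldimethylsilyloxy)-3,5-dimethoxyphenyl]propan-1-one (Mannich base, not isolated) | CC(C)N(CCC(=O)c1cc(OC)c(O[Si](C)(C)C(C)(C)C)c(OC)c1)C(C)C | intermediate
8 | 1-[4-(tert-butyldimethylsilyloxy)-3,5-dimethoxyphenyl]prop-2-en-1-one | C=CC(=O)c1cc(OC)c(O[Si](C)(C)C(C)(C)C)c(OC)c1 | intermediate
9 | 3-{(R)-[4-(tert-butyldimethylsilyloxy)-3-methoxyphenyl][(S)-oxiran-2-yl]methoxy}-1-[4-(tert-butyldimethylsilyloxy)-3,5-dimethoxyphenyl]propan-1-one | COc1cc([C@@H](OCCC(=O)c2cc(OC)c(O[Si](C)(C)C(C)(C)C)c(OC)c2)[C@@H]3CO3)ccc1O[Si](C)(C)C(C)(C)C | intermediate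
10 | (Z)-trimethylsilyl enol ether of 9 (OSiMe3 and the C5H2 group cis on the C4=C7' bond) | COc1cc([C@@H](OC/C=C(\O[Si](C)(C)C)c2cc(OC)c(O[Si](C)(C)C(C)(C)C)c(OC)c2)[C@@H]3CO3)ccc1O[Si](C)(C)C(C)(C)C | intermediate
11 | (2S,3R,4R)-2-[4-(tert-butyldimethylsilyloxy)-3-methoxyphenyl]-4-[4-(tert-butyldimethylsilyloxy)-3,5-dimethoxybenzoyl]-3-[(trimethylsilyloxy)methyl]tetrahydrofuran (not isolated) | COc1cc([C@H]2OC[C@H](C(=O)c3cc(OC)c(O[Si](C)(C)C(C)(C)C)c(OC)c3)[C@@H]2CO[Si](C)(C)C)ccc1O[Si](C)(C)C(C)(C)C | intermediate
12 | (2S,3R,4R)-2-[4-(tert-butyldimethylsilyloxy)-3-methoxyphenyl]-4-[4-(tert-butyldimethylsilyloxy)-3,5-dimethoxybenzoyl]-3-(hydroxymethyl)tetrahydrofuran (2,3-trans, 3,4-cis) | COc1cc([C@H]2OC[C@H](C(=O)c3cc(OC)c(O[Si](C)(C)C(C)(C)C)c(OC)c3)[C@@H]2CO)ccc1O[Si](C)(C)C(C)(C)C | intermediate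
13 | (2S,3R,4S)-2-[4-(tert-butyldimethylsilyloxy)-3-methoxyphenyl]-4-[4-(tert-butyldimethylsilyloxy)-3,5-dimethoxybenzoyl]-3-(hydroxymethyl)tetrahydrofuran (all-trans, not isolated) | COc1cc([C@H]2OC[C@@H](C(=O)c3cc(OC)c(O[Si](C)(C)C(C)(C)C)c(OC)c3)[C@@H]2CO)ccc1O[Si](C)(C)C(C)(C)C | intermediate
14 | (2S,3R,4S)-4-(4-hydroxy-3,5-dimethoxybenzoyl)-2-(4-hydroxy-3-methoxyphenyl)-3-(hydroxymethyl)tetrahydrofuran | COc1cc([C@H]2OC[C@@H](C(=O)c3cc(OC)c(O)c(OC)c3)[C@@H]2CO)ccc1O | target

**Step count**

Total steps: 9. Longest linear sequence: 7 (steps 1, 2, 3, 6, 7, 8, 9).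

**Steps most likely to fail**

Step 8. The C3 radical may be captured by a second Cp2TiCl and eliminate (deoxygenation) before it cyclizes, or the iodine stage may not bring C7' cleanly to the ketone level (mixed oxidation levels, iodination of the electron-rich rings). The fallback uses known chemistry and separates ring closure from the oxidation-level adjustment. Setting out from 10, the standard reductive Nugent–RajanBabu cyclization with protic termination (Cp2TiCl from Cp2TiCl2 and Mn, THF; then 1 M HCl) should give the C7' carbinol diol F1 as a mixture at C7'. MnO2 in CH2Cl2, which oxidizes benzylic but not primary aliphatic alcohols, should then give 12, where the route is rejoined.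

Step 6. The epoxy alkoxide may undergo Payne rearrangement before it adds, or the hindered secondary alcohol may add so slowly that 8 oligomerizes. The fallback makes the ether before the oxirane. Setting out from 3, Sharpless kinetic resolution with L-(+)-diisopropyl tartrate and slightly more than half an equivalent of t-BuOOH should consume the (R)-alcohol as the antipodal epoxy alcohol F3 and leave the (S)-allylic alcohol F2. Oxa-Michael addition of F2 to 8 (PMe3 or catalytic t-BuOK, no oxirane present) should give the allyl ether ketone F4. Dimethyldioxirane in acetone should epoxidize the terminal alkene without Baeyer–Villiger oxidation of the aryl ketone and give 9 together with its oxirane-carbon epimer F5. Separation is not needed, because F5 passes through the epimeric enol silane F6 (step 7 conditions) to the same C3 radical in step 8. The route is rejoined at 9.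

Step 9. Epimerization at C4 may stay incomplete because the cis epimer rests as its cyclic hemiketal, or the base may trigger β-elimination of O1 and open the ring. The fallback blocks the hemiketal before equilibration. Setting out from 12, TBSCl/imidazole should cap the C9 hydroxyl and give the 3,4-cis tris-silyl ketone F7. DBU or catalytic NaOMe should then equilibrate this purely ketonic compound to the all-trans tris-silyl ketone F8. Buffered Bu4NF/AcOH removes all three silyl groups and gives 14.

**Further compounds**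

F1 | step 8 | (2S,3R,4R)-2-[4-(tert-butyldimethylsilyloxy)-3-methoxyphenyl]-4-{[4-(tert-butyldimethylsilyloxy)-3,5-dimethoxyphenyl](hydroxy)methyl}-3-(hydroxymethyl)tetrahydrofuran, both C7' epimers | COc1cc([C@H]2OC[C@H](C(O)c3cc(OC)c(O[Si](C)(C)C(C)(C)C)c(OC)c3)[C@@H]2CO)ccc1O[Si](C)(C)C(C)(C)C
F2 | step 6 | (S)-1-[4-(tert-butyldimethylsilyloxy)-3-methoxyphenyl]prop-2-en-1-ol | COc1cc([C@@H](O)C=C)ccc1O[Si](C)(C)C(C)(C)C
F3 | step 6 | (S)-[4-(tert-butyldimethylsilyloxy)-3-methoxyphenyl][(R)-oxiran-2-yl]methanol (enantiomer of 4, discarded) | COc1cc([C@H](O)[C@H]2CO2)ccc1O[Si](C)(C)C(C)(C)C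
F4 | step 6 | 3-{[(S)-1-[4-(tert-butyldimethylsilyloxy)-3-methoxyphenyl]prop-2-en-1-yl]oxy}-1-[4-(tert-butyldimethylsilyloxy)-3,5-dimethoxyphenyl]propan-1-one | COc1cc([C@@H](OCCC(=O)c2cc(OC)c(O[Si](C)(C)C(C)(C)C)c(OC)c2)C=C)ccc1O[Si](C)(C)C(C)(C)C
F5 | step 6 | 3-{(R)-[4-(tert-butyldimethylsilyloxy)-3-methoxyphenyl][(R)-oxiran-2-yl]methoxy}-1-[4-(tert-butyldimethylsilyloxy)-3,5-dimethoxyphenyl]propan-1-one (oxirane-carbon epimer of 9) | COc1cc([C@@H](OCCC(=O)c2cc(OC)c(O[Si](C)(C)C(C)(C)C)c(OC)c2)[C@H]3CO3)ccc1O[Si](C)(C)C(C)(C)C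
F6 | step 6 | (Z)-trimethylsilyl enol ether of F5 (oxirane-carbon epimer of 10) | COc1cc([C@@H](OC/C=C(\O[Si](C)(C)C)c2cc(OC)c(O[Si](C)(C)C(C)(C)C)c(OC)c2)[C@H]3CO3)ccc1O[Si](C)(C)C(C)(C)C
F7 | step 9 | (2S,3R,4R)-2-[4-(tert-butyldimethylsilyloxy)-3-methoxyphenyl]-4-[4-(tert-butyldimethylsilyloxy)-3,5-dimethoxybenzoyl]-3-[(tert-butyldimethylsilyloxy)methyl]tetrahydrofuran (3,4-cis) | COc1cc([C@H]2OC[C@H](C(=O)c3cc(OC)c(O[Si](C)(C)C(C)(C)C)c(OC)c3)[C@@H]2CO[Si](C)(C)C(C)(C)C)ccc1O[Si](C)(C)C(C)(C)C
F8 | step 9 | (2S,3R,4S)-2-[4-(tert-butyldimethylsilyloxy)-3-methoxyphenyl]-4-[4-(tert-butyldimethylsilyloxy)-3,5-dimethoxybenzoyl]-3-[(tert-butyldimethylsilyloxy)methyl]tetrahydrofuran (all-trans) | COc1cc([C@H]2OC[C@@H](C(=O)c3cc(OC)c(O[Si](C)(C)C(C)(C)C)c(OC)c3)[C@@H]2CO[Si](C)(C)C(C)(C)C)ccc1O[Si](C)(C)C(C)(C)C
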